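**Retrosynthetic overview**
- The target comes from acid hydrolysis of the C4 spiro-oxirane of a 14-membered 3-keto lactone; C2 is set by equilibration.
- The macrocycle comes from a C2–C3 macro-aldol of a C13 propanoate onto a C3 α-epoxy aldehyde, then oxidation. Ring order: oxirane first, 14-membered lactone second, oxirane opened last.
- The epoxy aldehyde comes from amine-catalysed asymmetric epoxidation (sets C4) of a 2-substituted acrolein, made by α-methylenation of a Claisen aldehyde (Claisen builds C3–C7 and the E C6=C7 alkene).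
- The C10–C11 diene bond comes from a borylation/Suzuki union of a 2-bromo-1-alkene (C5–C10 piece) with an (E)-iodoalkene propanoate (C11–C13 piece, C13 set by catalytic Et2Zn addition).
- C8 comes from an organocatalytic SOMO α-(2-bromoallylation) of propanal: the first stereocentre and the new step.

Numbering used below: C1 = lactone carbonyl, C2 = CHMe, C3 = ketone, C4 = C(OH)(CH2OH), C5–C12 along the chain, C13 = CH(Et)–O.

Assumption 1: the 2R epimer is the thermodynamically preferred one in the 3-keto lactone (C2–H is acidic), so C2 is set by equilibration.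

Assumption 2: each chiral catalyst is used in the enantiomer (or pseudoenantiomer) that delivers the configuration drawn; if the sense on these substrates is opposite to that of the closest published cases, the mirror-image catalyst is used.

**Step 1**
Reactants: 1 propanal; 2 (2-bromoprop-2-en-1-yl)trimethylsilane
Product: 3 (2S)-4-bromo-2-methylpent-4-enal
Conditions: (2R,5R)-5-benzyl-2-tert-butyl-3-methylimidazolidin-4-one·TFA (20 mol%), (NH4)2Ce(NO3)6 (2 equiv), NaHCO3, H2O, DME, –20 °C; solution of 3 used directly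
Reagents that add atoms: none
Why: Proposed new method: organo-SOMO α-allylation with a 2-haloallylsilane – the imidazolidinone forms the (E)-enamine of 1, tetravalent cerium oxidises it to a 3π-electron radical cation that adds through its unshielded face to the CH2 terminus of 2 (setting C8 as S), and the resulting α-bromo-β-silyl radical is oxidised by the second equivalent of oxidant and loses Me3Si+ to leave the 2-bromoalkene; the closest known reaction is the SOMO-activated α-allylation of aldehydes with allyl- and 2-substituted allyltrimethylsilanes, which has not been shown for a 2-bromoallylsilane or for propanal.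

**Step 2**
Reactants: 3 (2S)-4-bromo-2-methylpent-4-enal
Product: 4 (4S)-6-bromo-2,4-dimethylhepta-1,6-dien-3-ol (C3 epimers)
Conditions: CH2=C(CH3)MgBr (1.2 equiv), THF, –78 °C; then H2O
Reagents that add atoms: isopropenylmagnesium bromide CC(=C)[Mg]Br
Why: Grignard 1,2-addition to the aldehyde at –78 °C is faster than epimerisation at C8 or any reaction of the alkenyl bromide, and the new carbinol centre (C7) is formed as a mixture that is erased in step 7.

**Step 3**
Reactants: 5 prop-2-yn-1-ol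
Product: 7 (2E)-3-iodo-2-methylprop-2-en-1-ol, via alkenylalane 6 (not isolated)
Conditions: AlMe3 (3 equiv), Cp2ZrCl2 (0.25 equiv), CH2Cl2, 0 °C to rt; then I2, THF, –30 °C; aq K2CO3
Reagents that add atoms: trimethylaluminium C[Al](C)C; iodine II
Why: Negishi zirconium-catalysed carboalumination adds Me and Al syn across the alkyne with Me on the internal carbon, and iodinolysis of the C–Al bond with retention gives only the (E)-iodoalkene.

**Step 4**
Reactants: 7 (2E)-3-iodo-2-methylprop-2-en-1-ol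
Product: 8 (2E)-3-iodo-2-methylprop-2-enal
Conditions: MnO2 (15 equiv), CH2Cl2, rt
Reagents that add atoms: none
Why: Selective MnO2 oxidation of an allylic alcohol, which leaves the alkene geometry and the C–I bond untouched.

**Step 5**
Reactants: 8 (2E)-3-iodo-2-methylprop-2-enal
Product: 10 (1E,3R)-1-iodo-2-methylpent-1-en-3-yl propanoate, via ethylzinc alkoxide 9 (not isolated)
Conditions: Et2Zn (2 equiv), (+)-MIB (3-exo-morpholinoisoborneol, 5 mol%), hexanes/toluene, 0 °C; then (EtCO)2O, 0 °C to rt; H2O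
Reagents that add atoms: diethylzinc CC[Zn]CC; propanoic anhydride CCC(=O)OC(=O)CC
Why: Amino-alcohol-catalysed enantioselective addition of diethylzinc to the enal sets C13 (R) under catalyst control, and the zinc alkoxide is acylated in the same flask.

**Step 6**
Reactants: 4 (4S)-6-bromo-2,4-dimethylhepta-1,6-dien-3-ol; 10 (1E,3R)-1-iodo-2-methylpent-1-en-3-yl propanoate
Product: 12 (3R,4E,8S)-9-hydroxy-4,8,10-trimethyl-6-methylideneundeca-4,10-dien-3-yl propanoate (C9 epimers), via alkenylboronate 11 (not isolated)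
Conditions: 4, B2pin2, PdCl2(PPh3)2 (3 mol%), PPh3, KOPh, toluene, 50 °C; then 10, aq K3PO4, DMF, 50 °C
Reagents that add atoms: none
Why: Miyaura borylation of the 2-bromoalkene followed by Suzuki–Miyaura alkenyl–alkenyl coupling forms the C10–C11 bond with retention of the (E)-iodoalkene geometry, oxidative addition to C–I being much faster than ionisation of the hindered allylic ester.

**Step 7**
Reactants: 12 (3R,4E,8S)-9-hydroxy-4,8,10-trimethyl-6-methylideneundeca-4,10-dien-3-yl propanoate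
Product: 14 (3R,4E,8S,9E)-4,8,10-trimethyl-6-methylidene-13-oxotrideca-4,9-dien-3-yl propanoate, via allyl vinyl ether 13 (not isolated)
Conditions: ethyl vinyl ether (solvent), Hg(OAc)2 (0.3 equiv), reflux; evaporate; toluene, 110 °C (sealed tube)
Reagents that add atoms: ethyl vinyl ether C=COCC
Why: Mercury-catalysed transvinylation and Claisen [3,3] rearrangement through a chair with the C8 side chain equatorial give the (E)-trisubstituted C6=C7 alkene and the C3 aldehyde from both C7 epimers (minor Z isomer removed by chromatography), with C8 untouched.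

**Step 8**
Reactants: 14 (3R,4E,8S,9E)-4,8,10-trimethyl-6-methylidene-13-oxotrideca-4,9-dien-3-yl propanoate
Product: 15 (3R,4E,8S,9E)-12-formyl-4,8,10-trimethyl-6-methylidenetrideca-4,9,12-trien-3-yl propanoate
Conditions: 37% aq CH2O, pyrrolidine (10 mol%), propanoic acid (10 mol%), i-PrOH, 45 °C
Reagents that add atoms: formaldehyde C=O
Why: Amine-catalysed Mannich condensation–elimination (organocatalytic α-methylenation) converts the CH2–CHO unit into the 2-substituted acrolein without touching the ester or the other alkenes.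

**Step 9**
Reactants: 15 (3R,4E,8S,9E)-12-formyl-4,8,10-trimethyl-6-methylidenetrideca-4,9,12-trien-3-yl propanoate
Product: 16 (3R,4E,8S,9E)-11-[(2R)-2-formyloxiran-2-yl]-4,8,10-trimethyl-6-methylideneundeca-4,9-dien-3-yl propanoate
Conditions: 50% aq H2O2 (1.5 equiv), 9-amino-9-deoxy-epi-quinine (10 mol%), (R)-TRIP (chiral BINOL hydrogen phosphate, 10 mol%), THF, 50 °C
Reagents that add atoms: hydrogen peroxide OO
Why: Iminium-catalysed Weitz–Scheffer-type epoxidation of an α-branched enal – conjugate addition of H2O2 to the chiral iminium ion pair, then enamine ring closure on one face – sets C4 (R), while the unactivated alkenes and the diene do not react with H2O2.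

**Step 10**
Reactants: 16 (3R,4E,8S,9E)-11-[(2R)-2-formyloxiran-2-yl]-4,8,10-trimethyl-6-methylideneundeca-4,9-dien-3-yl propanoate
Product: 18 (3R,8R,9E,13S,14E)-8-ethyl-4-hydroxy-5,9,13,15-tetramethyl-11-methylidene-1,7-dioxaspiro[2.13]hexadeca-9,14-dien-6-one (macrolide C2/C3 epimers), via potassium enolate 17 (not isolated)
Conditions: KN(SiMe3)2 (1.5 equiv), THF, –78 °C, syringe-pump addition of 16 to 1 mM; then AcOH, –78 °C
Reagents that add atoms: none
Why: Macro-aldol addition of the propanoate potassium enolate to the non-enolisable epoxy aldehyde under high dilution closes the 14-membered ring at C2–C3, and the C2/C3 configurations do not matter because C3 is oxidised and C2 equilibrated in step 11.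

**Step 11**
Reactants: 18 (3R,8R,9E,13S,14E)-8-ethyl-4-hydroxy-5,9,13,15-tetramethyl-11-methylidene-1,7-dioxaspiro[2.13]hexadeca-9,14-dien-6-one
Product: 19 (3R,5R,8R,9E,13S,14E)-8-ethyl-5,9,13,15-tetramethyl-11-methylidene-1,7-dioxaspiro[2.13]hexadeca-9,14-diene-4,6-dione
Conditions: Dess–Martin periodinane, NaHCO3, CH2Cl2, 0 °C to rt; then Et3N (0.1 equiv), CH2Cl2, rt
Reagents that add atoms: none
Why: Dess–Martin oxidation gives the β-keto lactone, whose acidic C2–H lets amine-mediated enolisation converge both epimers on the preferred 2R configuration.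

**Step 12**
Reactants: 19 (3R,5R,8R,9E,13S,14E)-8-ethyl-5,9,13,15-tetramethyl-11-methylidene-1,7-dioxaspiro[2.13]hexadeca-9,14-diene-4,6-dione
Product: 20 (3R,5R,7E,9S,12E,14R)-14-ethyl-5-hydroxy-5-(hydroxymethyl)-3,7,9,13-tetramethyl-11-methylidene-1-oxacyclotetradeca-7,12-diene-2,4-dione (CNP0240796.7)
Conditions: HClO4 (5 mol%), THF/H2O 3:1, 0 °C to rt
Reagents that add atoms: water O
Why: Acid-catalysed hydrolysis of the α,β-epoxy ketone, in which water attacks the primary CH2 carbon (the tertiary carbon is deactivated by the adjacent carbonyl), so the C4–O bond and the 4R configuration are retained.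

**Compound list**
1 | propanal | CCC=O | starting material
2 | (2-bromoprop-2-en-1-yl)trimethylsilane | C=C(Br)C[Si](C)(C)C | starting material
3 | (2S)-4-bromo-2-methylpent-4-enal | C=C(Br)C[C@H](C)C=O | intermediate
4 | (4S)-6-bromo-2,4-dimethylhepta-1,6-dien-3-ol (C3 epimers) | C=C(Br)C[C@H](C)C(O)C(C)=C | intermediate
5 | prop-2-yn-1-ol | C#CCO | starting material
6 | (E)-alkenylalane Me2Al–CH=C(CH3)–CH2–O–AlMe2 | C[Al](C)/C=C(\C)CO[Al](C)C | intermediate (not isolated)
7 | (2E)-3-iodo-2-methylprop-2-en-1-ol | OC/C(C)=C/I | intermediate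
8 | (2E)-3-iodo-2-methylprop-2-enal | O=C/C(C)=C/I | intermediate
9 | ethylzinc (1E,3R)-1-iodo-2-methylpent-1-en-3-olate | I/C=C(\C)[C@@H](CC)O[Zn]CC | intermediate (not isolated)
10 | (1E,3R)-1-iodo-2-methylpent-1-en-3-yl propanoate | I/C=C(\C)[C@@H](CC)OC(=O)CC | intermediate
11 | (4S)-2,4-dimethyl-6-(4,4,5,5-tetramethyl-1,3,2-dioxaborolan-2-yl)hepta-1,6-dien-3-ol | C=C(B1OC(C)(C)C(C)(C)O1)C[C@H](C)C(O)C(C)=C | intermediate (not isolated)
12 | (3R,4E,8S)-9-hydroxy-4,8,10-trimethyl-6-methylideneundeca-4,10-dien-3-yl propanoate (C9 epimers) | C=C(/C=C(\C)[C@@H](CC)OC(=O)CC)C[C@H](C)C(O)C(C)=C | intermediate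
13 | (3R,4E,8S)-9-(ethenyloxy)-4,8,10-trimethyl-6-methylideneundeca-4,10-dien-3-yl propanoate | C=C(/C=C(\C)[C@@H](CC)OC(=O)CC)C[C@H](C)C(OC=C)C(C)=C | intermediate (not isolated)
14 | (3R,4E,8S,9E)-4,8,10-trimethyl-6-methylidene-13-oxotrideca-4,9-dien-3-yl propanoate | C=C(/C=C(\C)[C@@H](CC)OC(=O)CC)C[C@H](C)/C=C(\C)CCC=O | intermediate
15 | (3R,4E,8S,9E)-12-formyl-4,8,10-trimethyl-6-methylidenetrideca-4,9,12-trien-3-yl propanoate | C=C(/C=C(\C)[C@@H](CC)OC(=O)CC)C[C@H](C)/C=C(\C)CC(=C)C=O | intermediate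
16 | (3R,4E,8S,9E)-11-[(2R)-2-formyloxiran-2-yl]-4,8,10-trimethyl-6-methylideneundeca-4,9-dien-3-yl propanoate | C=C(/C=C(\C)[C@@H](CC)OC(=O)CC)C[C@H](C)/C=C(\C)C[C@]1(C=O)CO1 | intermediate
17 | potassium enolate of the propanoate of 16 | C=C(/C=C(\C)[C@@H](CC)OC(O[K])=CC)C[C@H](C)/C=C(\C)C[C@]1(C=O)CO1 | intermediate (not isolated)
18 | (3R,8R,9E,13S,14E)-8-ethyl-4-hydroxy-5,9,13,15-tetramethyl-11-methylidene-1,7-dioxaspiro[2.13]hexadeca-9,14-dien-6-one (14-membered lactone with C4 spiro-oxirane, C3–OH, C2–Me; C2/C3 epimers) | C=C1/C=C(\C)[C@@H](CC)OC(=O)C(C)C(O)[C@]2(CO2)C/C(C)=C/[C@@H](C)C1 | intermediate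
19 | (3R,5R,8R,9E,13S,14E)-8-ethyl-5,9,13,15-tetramethyl-11-methylidene-1,7-dioxaspiro[2.13]hexadeca-9,14-diene-4,6-dione (3-keto lactone with C4 spiro-oxirane) | C=C1/C=C(\C)[C@@H](CC)OC(=O)[C@H](C)C(=O)[C@]2(CO2)C/C(C)=C/[C@@H](C)C1 | intermediate
20 | (3R,5R,7E,9S,12E,14R)-14-ethyl-5-hydroxy-5-(hydroxymethyl)-3,7,9,13-tetramethyl-11-methylidene-1-oxacyclotetradeca-7,12-diene-2,4-dione | C=C1/C=C(\C)[C@@H](CC)OC(=O)[C@H](C)C(=O)[C@](O)(CO)C/C(C)=C/[C@@H](C)C1 | target

**Step count**
Total: 12 steps. Longest linear sequence: 10 steps (5 → 7 → 8 → 10 → 12 → 14 → 15 → 16 → 18 → 19 → 20, steps 3–12). The branch from propanal is 9 steps.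

**Three steps most likely to fail, with fallbacks**

Step 1 (the proposed new SOMO variant). The bromine lowers the nucleophilicity of the allylsilane, and propanal and 3 are volatile, so yield or ee may be poor. The fallback uses only known chemistry, sets out from 1 and comes back at 14.
- Propanal 1 is alkylated with ethyl 2-(bromomethyl)acrylate under enamine catalysis ((R)-α,α-diphenylprolinol trimethylsilyl ether, DABCO, an established SN2′-type α-alkylation) to give ethyl (4S)-4-methyl-2-methylidene-5-oxopentanoate F1.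
- CH2=C(CH3)MgBr at –78 °C gives ethyl (4S)-5-hydroxy-4,6-dimethyl-2-methylidenehept-6-enoate F2.
- Johnson–Claisen rearrangement (triethyl orthoacetate, cat. propanoic acid, 140 °C) gives diethyl (4S,5E)-4,6-dimethyl-2-methylidenenon-5-enedioate F3.
- iBu2AlH reduces both esters to (4S,5E)-4,6-dimethyl-2-methylidenenon-5-ene-1,9-diol F4.
- MnO2 oxidises only the allylic alcohol to (4S,5E)-9-hydroxy-4,6-dimethyl-2-methylidenenon-5-enal F5.
- Wittig reaction with 2-(triphenylphosphoranylidene)pentan-3-one gives (4E,8S,9E)-13-hydroxy-4,8,10-trimethyl-6-methylidenetrideca-4,9-dien-3-one F6.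
- CBS reduction ((S)-Me-oxazaborolidine, BH3·SMe2) sets C13 and gives (3R,4E,8S,9E)-4,8,10-trimethyl-6-methylidenetrideca-4,9-diene-3,13-diol F7.
- TEMPO/PhI(OAc)2 oxidises the primary alcohol to (4E,6S,9E,11R)-11-hydroxy-4,6,10-trimethyl-8-methylidenetrideca-4,9-dienal F8.
- Propanoylation ((EtCO)2O, DMAP) returns to 14.

Step 9 (amine-catalysed epoxidation). The sense and level of induction on this 2-alkylacrolein are untested, and the epoxy aldehyde is sensitive to the peroxide medium. The fallback sets out from 15 and comes back at 16.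
- Luche reduction (NaBH4, CeCl3·7H2O, MeOH, –40 °C) gives (3R,4E,8S,9E)-12-(hydroxymethyl)-4,8,10-trimethyl-6-methylidenetrideca-4,9,12-trien-3-yl propanoate F9.
- Sharpless asymmetric epoxidation (Ti(OiPr)4, L-(+)-diethyl tartrate, t-BuOOH, 4 Å sieves, CH2Cl2, –20 °C), directed by the allylic hydroxyl, gives (3R,4E,8S,9E)-11-[(2S)-2-(hydroxymethyl)oxiran-2-yl]-4,8,10-trimethyl-6-methylideneundeca-4,9-dien-3-yl propanoate F10.
- Dess–Martin oxidation returns to 16.

Step 10 (macro-aldol). Oligomerisation, silylamide attack on the aldehyde or retro-aldol may win over ring closure. The fallback closes the ring at C10–C11 instead; it sets out from 4 (10 is used again) and comes back at 19.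
- Compound 4 is taken through the transvinylation/Claisen, α-methylenation and amine-catalysed epoxidation of steps 7–9 before any coupling. This gives in turn (4E,6S)-8-bromo-4,6-dimethylnona-4,8-dienal F11, (4E,6S)-8-bromo-4,6-dimethyl-2-methylidenenona-4,8-dienal F12 and (2R)-2-[(2E,4S)-6-bromo-2,4-dimethylhepta-2,6-dien-1-yl]oxirane-2-carbaldehyde F13.
- The lithium enolate of 10 (LiN(SiMe3)2, THF, –78 °C) adds to F13 in an ordinary intermolecular aldol reaction to give (1E,3R)-1-iodo-2-methylpent-1-en-3-yl 3-{(2R)-2-[(2E,4S)-6-bromo-2,4-dimethylhepta-2,6-dien-1-yl]oxiran-2-yl}-3-hydroxy-2-methylpropanoate F14.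
- Dess–Martin oxidation gives (1E,3R)-1-iodo-2-methylpent-1-en-3-yl 3-{(2R)-2-[(2E,4S)-6-bromo-2,4-dimethylhepta-2,6-dien-1-yl]oxiran-2-yl}-2-methyl-3-oxopropanoate F15.
- Miyaura borylation of the iodoalkene (B2pin2, PdCl2(dppf), KOPh) gives the (1E)-1-(4,4,5,5-tetramethyl-1,3,2-dioxaborolan-2-yl) analogue of F15, boronate F16, which is not isolated.
- Intramolecular Suzuki coupling onto the 2-bromoalkene (aq K3PO4, high dilution), followed by the C2 equilibration of step 11, gives 19.

**Further compounds**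
F1 | step 1 | ethyl (4S)-4-methyl-2-methylidene-5-oxopentanoate | CCOC(=O)C(=C)C[C@H](C)C=O
F2 | step 1 | ethyl (4S)-5-hydroxy-4,6-dimethyl-2-methylidenehept-6-enoate (C5 epimers) | CCOC(=O)C(=C)C[C@H](C)C(O)C(C)=C
F3 | step 1 | diethyl (4S,5E)-4,6-dimethyl-2-methylidenenon-5-enedioate | CCOC(=O)C(=C)C[C@H](C)/C=C(\C)CCC(=O)OCC
F4 | step 1 | (4S,5E)-4,6-dimethyl-2-methylidenenon-5-ene-1,9-diol | OCC(=C)C[C@H](C)/C=C(\C)CCCO
F5 | step 1 | (4S,5E)-9-hydroxy-4,6-dimethyl-2-methylidenenon-5-enal | O=CC(=C)C[C@H](C)/C=C(\C)CCCO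
F6 | step 1 | (4E,8S,9E)-13-hydroxy-4,8,10-trimethyl-6-methylidenetrideca-4,9-dien-3-one | CCC(=O)/C(C)=C/C(=C)C[C@H](C)/C=C(\C)CCCO
F7 | step 1 | (3R,4E,8S,9E)-4,8,10-trimethyl-6-methylidenetrideca-4,9-diene-3,13-diol | CC[C@@H](O)/C(C)=C/C(=C)C[C@H](C)/C=C(\C)CCCO
F8 | step 1 | (4E,6S,9E,11R)-11-hydroxy-4,6,10-trimethyl-8-methylidenetrideca-4,9-dienal | CC[C@@H](O)/C(C)=C/C(=C)C[C@H](C)/C=C(\C)CCC=O
F9 | step 9 | (3R,4E,8S,9E)-12-(hydroxymethyl)-4,8,10-trimethyl-6-methylidenetrideca-4,9,12-trien-3-yl propanoate | C=C(/C=C(\C)[C@@H](CC)OC(=O)CC)C[C@H](C)/C=C(\C)CC(=C)CO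
F10 | step 9 | (3R,4E,8S,9E)-11-[(2S)-2-(hydroxymethyl)oxiran-2-yl]-4,8,10-trimethyl-6-methylideneundeca-4,9-dien-3-yl propanoate | C=C(/C=C(\C)[C@@H](CC)OC(=O)CC)C[C@H](C)/C=C(\C)C[C@]1(CO)CO1
F11 | step 10 | (4E,6S)-8-bromo-4,6-dimethylnona-4,8-dienal | C=C(Br)C[C@H](C)/C=C(\C)CCC=O
F12 | step 10 | (4E,6S)-8-bromo-4,6-dimethyl-2-methylidenenona-4,8-dienal | C=C(Br)C[C@H](C)/C=C(\C)CC(=C)C=O
F13 | step 10 | (2R)-2-[(2E,4S)-6-bromo-2,4-dimethylhepta-2,6-dien-1-yl]oxirane-2-carbaldehyde | C=C(Br)C[C@H](C)/C=C(\C)C[C@]1(C=O)CO1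
F14 | step 10 | (1E,3R)-1-iodo-2-methylpent-1-en-3-yl 3-{(2R)-2-[(2E,4S)-6-bromo-2,4-dimethylhepta-2,6-dien-1-yl]oxiran-2-yl}-3-hydroxy-2-methylpropanoate (C2/C3 epimers) | I/C=C(\C)[C@@H](CC)OC(=O)C(C)C(O)[C@]1(CO1)C/C(C)=C/[C@@H](C)CC(Br)=C
F15 | step 10 | (1E,3R)-1-iodo-2-methylpent-1-en-3-yl 3-{(2R)-2-[(2E,4S)-6-bromo-2,4-dimethylhepta-2,6-dien-1-yl]oxiran-2-yl}-2-methyl-3-oxopropanoate (C2 epimers) | I/C=C(\C)[C@@H](CC)OC(=O)C(C)C(=O)[C@]1(CO1)C/C(C)=C/[C@@H](C)CC(Br)=C
F16 | step 10 | (1E,3R)-2-methyl-1-(4,4,5,5-tetramethyl-1,3,2-dioxaborolan-2-yl)pent-1-en-3-yl 3-{(2R)-2-[(2E,4S)-6-bromo-2,4-dimethylhepta-2,6-dien-1-yl]oxiran-2-yl}-2-methyl-3-oxopropanoate | CC1(C)OB(OC1(C)C)/C=C(\C)[C@@H](CC)OC(=O)C(C)C(=O)[C@]2(CO2)C/C(C)=C/[C@@H](C)CC(Br)=C
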